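One easy step comes first: the delta run reached 51.6% of target in 10.0 d, and the gamma run reached 16.8% in 20.0 d.

in all of them: free catalyst 10 mol%; added ligand 78 mM
- gamma: starting material 0.54 M; second substrate 2 equiv; reagent 1.5 equiv; temperature 65 °C; run made earlier
- delta: starting material 0.80 M; second substrate 2 equiv; reagent 2.2 equiv; temperature 76 °C; run made earlier
- ash: starting material 0.80 M; second substrate 2.00 equiv; reagent 1.50 equiv; temperature 60 °C; time 15 d
- birch: starting material 0.80 M; second substrate 2.00 equiv; reagent 1.50 equiv; temperature 80 °C; time 15 d

- gamma (time / d: target / %): 1.25: 1.1; 3.00: 4.0; 8.00: 7.0; 20.0: 16.8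
- delta (time / d: target / %): 0.625: 3.5; 1.25: 9.9; 4.00: 26.2; 10.0: 51.6

(standard deviation of a reading: 1 percentage point)

* the flask that comes out highest in amount of target, in percent of the starting material charged, or "all alike" when all lie within 1.5 percentage points (ash / birch / all alike)
* target at the end, in percent of the starting material charged, ash
* target at the end, in percent of the starting material charged, birch

- steps thought possible: starting material + free catalyst <-> catalyst intermediate A; reagent + catalyst intermediate A -> free catalyst + target; second substrate + free catalyst <-> catalyst intermediate B; reagent + catalyst intermediate B -> free catalyst + second product; free catalyst + added ligand <-> idle complex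

Starting material and second substrate can each bind free catalyst, reagent can turn each bound form into its product, and added ligand can hold free catalyst as idle complex. I read the last reading of each run as first order in starting material, a pseudo-first-order constant. That gave 0.0726 d⁻¹ for delta and 0.00920 d⁻¹ for gamma.

I assumed that second substrate holds most of the catalyst as catalyst intermediate B, the resting state. The constant should then go as reagent times catalyst over second substrate. Catalyst and second substrate rose together from gamma to delta and cancel, so reagent concentration explains a factor 2.17. That left a factor 3.63 for going from 65 °C to 76 °C.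

Birch differs from delta in reagent and temperature. Scaling both gave 0.0791 d⁻¹ and 8.76 d. This is the target half-life, the time in which half of the starting material becomes target while reagent lasts. The same scaling gave ash 0.00758 d⁻¹ and 91.4 d.

So 15 d is 1.71 half-lives in birch, giving 69.5%, and 0.164 in ash, giving 10.7%. The readings show target and not reagent, so they gave me no time for the reagent to go. I committed to the figure for ash, to something lower for birch, and to birch as the higher flask.

The forecast said birch, with 17% for ash, above my figure, and 55% for birch, of which it wrote “Reagent consumption, including the second product, lowers this”.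

Ash gave 9.17% and birch 37.8%, so birch came out higher.

    starting material + free catalyst ⇌ catalyst intermediate A (K = 0.460 M⁻¹, k = 1.25 × 10⁻⁴ M⁻¹ s⁻¹, Ea = 81.0 kJ mol⁻¹, ΔH = 40.0 kJ mol⁻¹)
    reagent + catalyst intermediate A → free catalyst + target (k = 0.00200 M⁻¹ s⁻¹, Ea = 90.0 kJ mol⁻¹)
    second substrate + free catalyst ⇌ catalyst intermediate B (K = 7.25 M⁻¹, k = 0.00150 M⁻¹ s⁻¹, Ea = 71.0 kJ mol⁻¹, ΔH = −44.0 kJ mol⁻¹)
    reagent + catalyst intermediate B → free catalyst + second product (k = 7.05 × 10⁻⁵ M⁻¹ s⁻¹, Ea = 100 kJ mol⁻¹)
    free catalyst + added ligand ⇌ idle complex (K = 9.54 M⁻¹, k = 3.00 × 10⁻⁴ M⁻¹ s⁻¹, Ea = 61.0 kJ mol⁻¹, ΔH = −50.0 kJ mol⁻¹)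
    (constants at 80 °C)

In birch, the step making second product had half its turnover up to 15 d behind it by 1.24 d, far sooner than my target half-life of 8.76 d. At 7.50 d birch's reagent, the limiting reagent, stood at 1.04% of its charge and target at 36.9%, where my half-life gives 44.7%; target ended at 37.8%. A neighbour like birch with 2.5 mol% of free catalyst gets, on my scaling with catalyst, a target half-life of 35.1 d, which gives 25.6%. The computed result is 26.3%, with 15% of its reagent left.

The data come from a simulation for substances that don't exist; scatter was added.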